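**Plan**

- Retrosynthesis first opens the O–C8 and O–C8′ bonds of the two 2,5-dihydrofuran rings (O–C5–C6=C7–C8). This leads back to the 5,6- and 5′,6′-oxiranes of the C2-symmetric bis(vinyl oxirane) violaxanthin. The enabling feature is that each oxirane carbon C6 carries the C7=C8 end of the polyene: the C6–O bond is tertiary and allylic, and C8 lies 1,3 to the oxygen that stays on C5.
- The C40 chain is then cut at C11=C12 and C11′=C12′ (double Wittig) into two C15 epoxy dienals and one C10 bis-ylide. The C15 unit is cut at C7=C8 (Horner–Wadsworth–Emmons) into a C10 epoxy aldehyde and a C5 phosphonate.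
- The oxirane (Sharpless epoxidation) and the ring–C7 bond (carbonylation of an enol triflate) lead back to (4R,6R)-actinol.
- Forward order: bought carbocycle → oxirane → C15 chain → C40 chain carrying both oxiranes → desilylation → both three-membered rings expanded to five-membered rings in the last step.
- Stereochemistry: C3/C3′ come from actinol. C5/C5′ (and the transient C6/C6′) come from reagent-controlled Sharpless epoxidation. C8/C8′ arise in the ring expansion, which is not expected to be face-selective, so the (8R,8′R) isomer is isolated and the others are re-equilibrated with acid. Chain geometry comes from E-selective olefination and thermal isomerisation.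

Key step: step 13

Assumption: (4R,6R)-actinol (1) is bought enantiopure, and phosphonate 9 is used as the commercial E/Z mixture because its allyl anion equilibrates before olefination. TBS = tert-butyldimethylsilyl.

**Route**

Step 1
Reactants: 1 (4R,6R)-4-hydroxy-2,2,6-trimethylcyclohexan-1-one
Product: 2 (4R,6R)-4-(TBS-oxy)-2,2,6-trimethylcyclohexan-1-one
Conditions: TBSCl, imidazole, DMF, rt
Reagents that add atoms: tert-butyldimethylsilyl chloride, C[Si](C)(Cl)C(C)(C)C
Why: Standard silylation of an unhindered secondary alcohol gives an ether that survives base, hydride, palladium and oxidants, and the carbinol centre (future C3/C3′) is untouched.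

Step 2
Reactants: 2 (4R,6R)-4-(TBS-oxy)-2,2,6-trimethylcyclohexan-1-one
Product: 4 (4R)-4-(TBS-oxy)-2,6,6-trimethylcyclohex-1-en-1-yl trifluoromethanesulfonate, via lithium enolate 3 (not isolated)
Conditions: LiN(i-Pr)2, THF, −78 °C; then PhNTf2, −78 → 0 °C
Reagents that add atoms: N-phenylbis(trifluoromethanesulfonimide), O=S(=O)(N(c1ccccc1)S(=O)(=O)C(F)(F)F)C(F)(F)F
Why: The ketone has a single α-hydrogen, so only one enolate can form and its O-sulfonylation gives the tetrasubstituted enol triflate (enol triflate formation), the methyl-bearing stereocentre being erased on purpose.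

Step 3
Reactants: 4 (4R)-4-(TBS-oxy)-2,6,6-trimethylcyclohex-1-en-1-yl trifluoromethanesulfonate
Product: 5 methyl (4R)-4-(TBS-oxy)-2,6,6-trimethylcyclohex-1-ene-1-carboxylate
Conditions: Pd(OAc)2 (5 mol%), PPh3 (10 mol%), CO (1 atm), Et3N, MeOH/DMF, 60 °C
Reagents that add atoms: carbon monoxide, [C-]#[O+]; methanol, CO
Why: Oxidative addition of zerovalent palladium into the vinyl C–OTf bond, CO insertion and methanolysis of the acylpalladium species (alkoxycarbonylation of an enol triflate) attach the future C7 to the tetrasubstituted alkene.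

Step 4
Reactants: 5 methyl (4R)-4-(TBS-oxy)-2,6,6-trimethylcyclohex-1-ene-1-carboxylate
Product: 6 [(4R)-4-(TBS-oxy)-2,6,6-trimethylcyclohex-1-en-1-yl]methanol
Conditions: i-Bu2AlH (2.5 equiv), CH2Cl2, −78 → 0 °C; aq. KNaC4H4O6 work-up
Reagents that add atoms: none
Why: 1,2-Reduction of the conjugated ester (DIBAL reduction) gives the primary allylic alcohol that is needed to bind the epoxidation catalyst.

Step 5
Reactants: 6 [(4R)-4-(TBS-oxy)-2,6,6-trimethylcyclohex-1-en-1-yl]methanol
Product: 7 [(1R,4S,6R)-4-(TBS-oxy)-2,2,6-trimethyl-7-oxabicyclo[4.1.0]heptan-1-yl]methanol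
Conditions: Ti(OiPr)4 (20 mol%), D-(−)-diethyl tartrate (24 mol%), t-BuOOH (decane solution), 4 Å molecular sieves, CH2Cl2, −20 °C
Reagents that add atoms: tert-butyl hydroperoxide, CC(C)(C)OO
Why: Katsuki–Sharpless asymmetric epoxidation delivers oxygen under reagent control, and D-(−)-diethyl tartrate (the enantiomer that turns geraniol into its (2R,3R)-epoxide) epoxidises this ring-tied geraniol analogue on the face anti to the silyloxy group, setting both oxirane carbons (1R,6R; C6 and C5 of the carotenoid skeleton).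

Step 6
Reactants: 7 [(1R,4S,6R)-4-(TBS-oxy)-2,2,6-trimethyl-7-oxabicyclo[4.1.0]heptan-1-yl]methanol
Product: 8 (1S,4S,6R)-4-(TBS-oxy)-2,2,6-trimethyl-7-oxabicyclo[4.1.0]heptane-1-carbaldehyde
Conditions: (n-Pr4N)RuO4 (5 mol%), N-methylmorpholine N-oxide, 4 Å molecular sieves, CH2Cl2, rt
Reagents that add atoms: none
Why: Ley–Griffith oxidation under neutral conditions converts the primary alcohol into the non-enolisable epoxy aldehyde without opening the oxirane (the descriptor at C1 changes only through the priority rules).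

Step 7
Reactants: 8 (1S,4S,6R)-4-(TBS-oxy)-2,2,6-trimethyl-7-oxabicyclo[4.1.0]heptane-1-carbaldehyde; 9 diethyl (3-cyano-2-methylallyl)phosphonate
Product: 11 (2E,4E)-5-[(1S,4S,6R)-4-(TBS-oxy)-2,2,6-trimethyl-7-oxabicyclo[4.1.0]heptan-1-yl]-3-methylpenta-2,4-dienenitrile, via sodium phosphonate carbanion 10 (not isolated)
Conditions: 9 (1.5 equiv), NaH, THF, 0 °C; then 8, 0 °C → rt; chromatography
Reagents that add atoms: none
Why: Vinylogous Horner–Wadsworth–Emmons olefination through the α-carbon of the stabilised allyl anion should give the E-configured C7=C8 bond and mainly the E trisubstituted C9=C10 bond (the 9Z isomer is removed by chromatography), with the oxirane stereocentres untouched.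

Step 8
Reactants: 11 (2E,4E)-5-[(1S,4S,6R)-4-(TBS-oxy)-2,2,6-trimethyl-7-oxabicyclo[4.1.0]heptan-1-yl]-3-methylpenta-2,4-dienenitrile
Product: 13 (2E,4E)-5-[(1S,4S,6R)-4-(TBS-oxy)-2,2,6-trimethyl-7-oxabicyclo[4.1.0]heptan-1-yl]-3-methylpenta-2,4-dienal, via aluminium aldimine 12 (not isolated)
Conditions: i-Bu2AlH (1.2 equiv), toluene, −78 °C; then wet silica gel, 0 °C
Reagents that add atoms: water, O
Why: Single hydride addition to the nitrile gives the N-aluminio aldimine, which is hydrolysed on neutral wet silica (nitrile-to-aldehyde reduction), so no acid meets the vinyl oxirane.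

Step 9
Reactants: 14 (2E,4E,6E)-2,7-dimethylocta-2,4,6-trienedial
Product: 16 (2E,4E,6E)-2,7-dimethylocta-2,4,6-triene-1,8-diol, via hydroxy aldehyde 15 (not isolated)
Conditions: NaBH4, MeOH/THF, 0 °C
Reagents that add atoms: none
Why: Borohydride 1,2-reduction of both conjugated aldehyde groups gives the bis-allylic diol with the three E double bonds intact.

Step 10
Reactants: 16 (2E,4E,6E)-2,7-dimethylocta-2,4,6-triene-1,8-diol
Product: 18 [(2E,4E,6E)-2,7-dimethylocta-2,4,6-triene-1,8-diyl]bis(triphenylphosphonium) dibromide, via mono-phosphonium bromide 17 (not isolated)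
Conditions: PPh3·HBr (2.1 equiv), MeOH, rt
Reagents that add atoms: triphenylphosphine hydrobromide, [Br-].c1ccc(cc1)[PH+](c1ccccc1)c1ccccc1
Why: Allylic alcohols are converted directly into allyl phosphonium salts by PPh3·HBr (acid-assisted allylic substitution at the primary terminus), and the acid is used here on the fragment that carries no oxirane.

Step 11
Reactants: 18 [(2E,4E,6E)-2,7-dimethylocta-2,4,6-triene-1,8-diyl]bis(triphenylphosphonium) dibromide; 13 (2E,4E)-5-[(1S,4S,6R)-4-(TBS-oxy)-2,2,6-trimethyl-7-oxabicyclo[4.1.0]heptan-1-yl]-3-methylpenta-2,4-dienal (2.1 equiv)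
Product: 21 (3S,5R,6S,3′S,5′R,6′S)-3,3′-bis(TBS-oxy)-5,6:5′,6′-diepoxy-5,6,5′,6′-tetrahydro-β,β-carotene (violaxanthin bis-TBS ether), via bis-ylide 19 (not isolated), via C25 ylide 20 (not isolated)
Conditions: NaOMe (2.2 equiv), MeOH/CH2Cl2, 0 °C → rt, dark, Ar; then n-heptane, 90 °C
Reagents that add atoms: none
Why: Double Wittig olefination forms C11=C12 and C11′=C12′ and with them the C40 nonaene, and the hindered 11Z isomers that the semi-stabilised ylide also gives are expected to isomerise thermally to the all-E chain while the basic medium leaves oxiranes and silyl ethers intact.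

Step 12
Reactants: 21 violaxanthin bis-TBS ether
Product: 23 (3S,5R,6S,3′S,5′R,6′S)-5,6:5′,6′-diepoxy-5,6,5′,6′-tetrahydro-β,β-carotene-3,3′-diol (violaxanthin), via mono-TBS violaxanthin 22 (not isolated)
Conditions: n-Bu4NF, THF, 0 °C → rt, dark
Reagents that add atoms: none
Why: Fluoride cleaves both secondary silyl ethers under non-acidic conditions (desilylation), so the acid-labile vinyl oxiranes survive until the last step.

Step 13
Reactants: 23 violaxanthin
Product: 25 (3S,5R,8R,3′S,5′R,8′R)-5,8:5′,8′-diepoxy-5,8,5′,8′-tetrahydro-β,β-carotene-3,3′-diol (target), via (8′R)-luteoxanthin 24 (not isolated)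
Conditions: HCl (5 mol%, dry, in Et2O), CH2Cl2, 0 °C, dark, Ar, short contact; Et3N quench; preparative HPLC
Reagents that add atoms: none
Why: Protonation of an oxirane oxygen lets the tertiary C6–O bond ionise, because C6 carries the C7=C8 end of the nonaene and the cation is spread over C6, C8 and the further chain; the oxygen, still bound to C5, then closes on C8, inserting C7 and C8 into the three-membered ring, and the primed end follows through mono-rearranged 24. The closest known reaction type is the acid-catalysed epoxide–furanoid rearrangement of carotenoid 5,6-epoxides, a case of the vinyl oxirane to 2,5-dihydrofuran ring expansion. Each dihydrofuran closes by O–C8 bond formation in a formally 5-endo-trig mode, which is unrestricted here because the acceptor is a planar allyl-type cation. C5 and C5′ keep their configuration because their C–O bonds are never broken, whereas C8 and C8′ are set by the face of the cation that the C5 oxygen attacks, for which the ring (methyl on one side, C4 methylene on the other) offers only a weak bias. The (8R,8′R) isomer is therefore to be isolated by HPLC and the (8R,8′S) and (8S,8′S) isomers returned to the same acid, where reversible C8–O ionisation should re-equilibrate them. The step also needs closure at C8 and not further along the chain, secured by ring size, and oxygen recapture in preference to a ring-contracting 1,2-shift or hydration to the 5,6-diol, secured by the polyene-stabilised cation (traces of dry protic acid at 0 °C, no Lewis acid) and exclusion of water.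

**Compound list**

1 | (4R,6R)-4-hydroxy-2,2,6-trimethylcyclohexan-1-one (actinol) | O=C1C(C)(C)C[C@H](O)C[C@H]1C | starting material
2 | (4R,6R)-4-(TBS-oxy)-2,2,6-trimethylcyclohexan-1-one | O=C1C(C)(C)C[C@H](O[Si](C)(C)C(C)(C)C)C[C@H]1C | intermediate
3 | lithium (4R)-4-(TBS-oxy)-2,6,6-trimethylcyclohex-1-en-1-olate | CC1=C([O-])C(C)(C)C[C@H](O[Si](C)(C)C(C)(C)C)C1.[Li+] | intermediate (not isolated)
4 | (4R)-4-(TBS-oxy)-2,6,6-trimethylcyclohex-1-en-1-yl trifluoromethanesulfonate | CC1=C(OS(=O)(=O)C(F)(F)F)C(C)(C)C[C@H](O[Si](C)(C)C(C)(C)C)C1 | intermediate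
5 | methyl (4R)-4-(TBS-oxy)-2,6,6-trimethylcyclohex-1-ene-1-carboxylate | CC1=C(C(=O)OC)C(C)(C)C[C@H](O[Si](C)(C)C(C)(C)C)C1 | intermediate
6 | [(4R)-4-(TBS-oxy)-2,6,6-trimethylcyclohex-1-en-1-yl]methanol | CC1=C(CO)C(C)(C)C[C@H](O[Si](C)(C)C(C)(C)C)C1 | intermediate
7 | [(1R,4S,6R)-4-(TBS-oxy)-2,2,6-trimethyl-7-oxabicyclo[4.1.0]heptan-1-yl]methanol | OC[C@]12C(C)(C)C[C@H](O[Si](C)(C)C(C)(C)C)C[C@@]1(C)O2 | intermediate
8 | (1S,4S,6R)-4-(TBS-oxy)-2,2,6-trimethyl-7-oxabicyclo[4.1.0]heptane-1-carbaldehyde | O=C[C@]12C(C)(C)C[C@H](O[Si](C)(C)C(C)(C)C)C[C@@]1(C)O2 | intermediate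
9 | diethyl (3-cyano-2-methylallyl)phosphonate (E/Z mixture) | CCOP(=O)(OCC)CC(C)=CC#N | starting material
10 | sodium salt of the carbanion of 9 | [Na+].CCOP(=O)(OCC)[CH-]C(C)=CC#N | intermediate (not isolated)
11 | (2E,4E)-5-[(1S,4S,6R)-4-(TBS-oxy)-2,2,6-trimethyl-7-oxabicyclo[4.1.0]heptan-1-yl]-3-methylpenta-2,4-dienenitrile | N#C/C=C(C)/C=C/[C@]12C(C)(C)C[C@H](O[Si](C)(C)C(C)(C)C)C[C@@]1(C)O2 | intermediate
12 | N-(diisobutylalumanyl) aldimine of 13 | CC(C)C[Al](CC(C)C)N=C/C=C(C)/C=C/[C@]12C(C)(C)C[C@H](O[Si](C)(C)C(C)(C)C)C[C@@]1(C)O2 | intermediate (not isolated)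
13 | (2E,4E)-5-[(1S,4S,6R)-4-(TBS-oxy)-2,2,6-trimethyl-7-oxabicyclo[4.1.0]heptan-1-yl]-3-methylpenta-2,4-dienal | O=C/C=C(C)/C=C/[C@]12C(C)(C)C[C@H](O[Si](C)(C)C(C)(C)C)C[C@@]1(C)O2 | intermediate
14 | (2E,4E,6E)-2,7-dimethylocta-2,4,6-trienedial | O=C/C(C)=C/C=C/C=C(C)/C=O | starting material
15 | (2E,4E,6E)-8-hydroxy-2,7-dimethylocta-2,4,6-trienal | O=C/C(C)=C/C=C/C=C(C)/CO | intermediate (not isolated)
16 | (2E,4E,6E)-2,7-dimethylocta-2,4,6-triene-1,8-diol | OC/C(C)=C/C=C/C=C(C)/CO | intermediate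
17 | [(2E,4E,6E)-8-hydroxy-2,7-dimethylocta-2,4,6-trien-1-yl]triphenylphosphonium bromide | [Br-].OC/C(C)=C/C=C/C=C(C)/C[P+](c1ccccc1)(c1ccccc1)c1ccccc1 | intermediate (not isolated)
18 | [(2E,4E,6E)-2,7-dimethylocta-2,4,6-triene-1,8-diyl]bis(triphenylphosphonium) dibromide | [Br-].[Br-].c1ccccc1[P+](c1ccccc1)(c1ccccc1)C/C(C)=C/C=C/C=C(C)/C[P+](c1ccccc1)(c1ccccc1)c1ccccc1 | intermediate
19 | C10 bis(triphenylphosphonium ylide) from 18 | c1ccccc1P(c1ccccc1)(c1ccccc1)=C/C(C)=C/C=C/C=C(C)/C=P(c1ccccc1)(c1ccccc1)c1ccccc1 | intermediate (not isolated)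
20 | C25 ylide after the first olefination (E isomer shown) | c1ccccc1P(c1ccccc1)(c1ccccc1)=C/C(C)=C/C=C/C=C(C)/C=C/C=C(C)/C=C/[C@]12C(C)(C)C[C@H](O[Si](C)(C)C(C)(C)C)C[C@@]1(C)O2 | intermediate (not isolated)
21 | (3S,5R,6S,3′S,5′R,6′S)-3,3′-bis(TBS-oxy)-5,6:5′,6′-diepoxy-5,6,5′,6′-tetrahydro-β,β-carotene | CC(/C=C/C=C(C)/C=C/[C@]12C(C)(C)C[C@H](O[Si](C)(C)C(C)(C)C)C[C@@]1(C)O2)=C\C=C\C=C(C)\C=C\C=C(C)\C=C\[C@]12C(C)(C)C[C@H](O[Si](C)(C)C(C)(C)C)C[C@@]1(C)O2 | intermediate
22 | violaxanthin mono-TBS ether | CC(/C=C/C=C(C)/C=C/[C@]12C(C)(C)C[C@H](O[Si](C)(C)C(C)(C)C)C[C@@]1(C)O2)=C\C=C\C=C(C)\C=C\C=C(C)\C=C\[C@]12C(C)(C)C[C@H](O)C[C@@]1(C)O2 | intermediate (not isolated)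
23 | (3S,5R,6S,3′S,5′R,6′S)-5,6:5′,6′-diepoxy-5,6,5′,6′-tetrahydro-β,β-carotene-3,3′-diol (violaxanthin) | CC(/C=C/C=C(C)/C=C/[C@]12C(C)(C)C[C@H](O)C[C@@]1(C)O2)=C\C=C\C=C(C)\C=C\C=C(C)\C=C\[C@]12C(C)(C)C[C@H](O)C[C@@]1(C)O2 | intermediate
24 | (3S,5R,6S,3′S,5′R,8′R)-5,6:5′,8′-diepoxy-5,6,5′,8′-tetrahydro-β,β-carotene-3,3′-diol ((8′R)-luteoxanthin) | CC(/C=C/C=C(C)/C=C/[C@]12C(C)(C)C[C@H](O)C[C@@]1(C)O2)=C\C=C\C=C(C)\C=C\C=C(/C)[C@H]1C=C2C(C)(C)C[C@H](O)C[C@@]2(C)O1 | intermediate (not isolated)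
25 | (3S,5R,8R,3′S,5′R,8′R)-5,8:5′,8′-diepoxy-5,8,5′,8′-tetrahydro-β,β-carotene-3,3′-diol | CC(/C=C/C=C(\C)[C@H]1C=C2C(C)(C)C[C@H](O)C[C@@]2(C)O1)=C\C=C\C=C(C)\C=C\C=C(/C)[C@H]1C=C2C(C)(C)C[C@H](O)C[C@@]2(C)O1 | target

**Summary**

Total steps: 13. Longest linear sequence: 11 steps (steps 1–8 and 11–13, from 1); the C10 branch has 2 steps (9 and 10).

Steps most likely to fail:

1. Step 13. The oxygen recapture at C8 and C8′ is expected to show poor facial selectivity, so three C40 diastereomers arise and the wanted one must be separated; prolonged acid contact may also degrade or isomerise the polyene. The fallback sets out from 13 and returns at 25. It moves the ring expansion to the C15 stage, where only two C8 epimers form and can be separated on silica. NaBH4 reduction of 13 gives (2E,4E)-5-[(1S,4S,6R)-4-(TBS-oxy)-2,2,6-trimethyl-7-oxabicyclo[4.1.0]heptan-1-yl]-3-methylpenta-2,4-dien-1-ol F1. Catalytic pyridinium p-toluenesulfonate in CH2Cl2 at 0 °C expands its vinyl oxirane, and the (8R) epimer, (2E)-3-[(2R,6S,7aR)-6-(TBS-oxy)-4,4,7a-trimethyl-2,4,5,6,7,7a-hexahydro-1-benzofuran-2-yl]but-2-en-1-ol F2, is kept while the (8S) epimer is re-equilibrated with the same acid. MnO2 oxidation gives the corresponding but-2-enal F3. Double Wittig reaction of F3 with 18 under the neutral 1,2-epoxybutane protocol (to spare the doubly allylic C8–H) gives auroxanthin bis-TBS ether F4, and n-Bu4NF then gives 25.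

2. Step 5. Epoxidation of the hindered tetrasubstituted alkene may be slow, reagent control of the face may be incomplete, and the titanium reagent may open the product oxirane.

3. Step 11. The second olefination may stall at the C25 stage, and Z geometry at the new double bonds may persist, so that the thermal isomerisation stresses the bis-oxirane. The fallback sets out from 16 and returns at 21. PBr3 with pyridine in Et2O at −10 °C gives (2E,4E,6E)-1,8-dibromo-2,7-dimethylocta-2,4,6-triene F5. Arbuzov reaction with P(OEt)3 gives tetraethyl [(2E,4E,6E)-2,7-dimethylocta-2,4,6-triene-1,8-diyl]bis(phosphonate) F6. Double Horner–Wadsworth–Emmons reaction of F6 (NaH, THF) with two equivalents of 13 should give 21 with E geometry at both new bonds and without a heating stage.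

Further compounds
F1 | step 13 | (2E,4E)-5-[(1S,4S,6R)-4-(TBS-oxy)-2,2,6-trimethyl-7-oxabicyclo[4.1.0]heptan-1-yl]-3-methylpenta-2,4-dien-1-ol | OC/C=C(C)/C=C/[C@]12C(C)(C)C[C@H](O[Si](C)(C)C(C)(C)C)C[C@@]1(C)O2
F2 | step 13 | (2E)-3-[(2R,6S,7aR)-6-(TBS-oxy)-4,4,7a-trimethyl-2,4,5,6,7,7a-hexahydro-1-benzofuran-2-yl]but-2-en-1-ol | OC/C=C(C)/[C@H]1C=C2C(C)(C)C[C@H](O[Si](C)(C)C(C)(C)C)C[C@@]2(C)O1
F3 | step 13 | (2E)-3-[(2R,6S,7aR)-6-(TBS-oxy)-4,4,7a-trimethyl-2,4,5,6,7,7a-hexahydro-1-benzofuran-2-yl]but-2-enal | O=C/C=C(C)/[C@H]1C=C2C(C)(C)C[C@H](O[Si](C)(C)C(C)(C)C)C[C@@]2(C)O1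
F4 | step 13 | (3S,5R,8R,3′S,5′R,8′R)-3,3′-bis(TBS-oxy)-5,8:5′,8′-diepoxy-5,8,5′,8′-tetrahydro-β,β-carotene | CC(/C=C/C=C(\C)[C@H]1C=C2C(C)(C)C[C@H](O[Si](C)(C)C(C)(C)C)C[C@@]2(C)O1)=C\C=C\C=C(C)\C=C\C=C(/C)[C@H]1C=C2C(C)(C)C[C@H](O[Si](C)(C)C(C)(C)C)C[C@@]2(C)O1
F5 | step 11 | (2E,4E,6E)-1,8-dibromo-2,7-dimethylocta-2,4,6-triene | BrC/C(C)=C/C=C/C=C(C)/CBr
F6 | step 11 | tetraethyl [(2E,4E,6E)-2,7-dimethylocta-2,4,6-triene-1,8-diyl]bis(phosphonate) | CCOP(=O)(OCC)C/C(C)=C/C=C/C=C(C)/CP(=O)(OCC)OCC
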